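**Retrosynthetic overview**
1. Target 25 ⇒ global O-debenzylation of butenolide 24 ⇒ dehydration of hydroxylactone 23 ⇒ intramolecular aldol of the α-(methoxyacetoxy)-β-keto ester 21. The butenolide ring is closed last.
2. 21 ⇒ quaternary α-hydroxy-β-keto ester 19 ⇒ key C–C bond: intermolecular aldol of the Seebach dioxolanone enolate 16 with 3,4-bis(benzyloxy)benzaldehyde 15, followed by oxidation.
3. Dioxolanone 14 ⇒ (R)-aryl-lactate 11 ⇒ aryl Grignard 10 + methyl (R)-glycidate 9.
4. Chroman 8 ⇒ Jacobsen epoxidation and benzylic hydride opening of chromene 5 ⇒ 4-bromophenol 1 + 3-chloro-3-methylbut-1-yne 2.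
5. Ring order: pyran ring (step 2), temporary dioxolanone (step 8), butenolide (steps 13–14).

Assumption: the SMILES is read as (S) at the quaternary lactone carbon and (S) at the chromanol carbon, and compounds 9, 13, 15 and 20 are bought.

**Step 1**
Reactants: 1 4-bromophenol; 2 3-chloro-3-methylbut-1-yne
Product: 3 1-bromo-4-[(2-methylbut-3-yn-2-yl)oxy]benzene
Conditions: DBU (1.3 equiv), CuCl2·2H2O (0.1 mol%), MeCN, 0 °C
Reagents that add atoms: none
Why: Copper-catalysed O-propargylation of the phenoxide (a Williamson-type etherification through a copper-stabilised tertiary propargyl cation) is the standard entry to aryl 1,1-dimethylpropargyl ethers and leaves the aryl bromide alone.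

**Step 2**
Reactants: 3 1-bromo-4-[(2-methylbut-3-yn-2-yl)oxy]benzene
Product: 5 6-bromo-2,2-dimethyl-2H-chromene, via allenylphenol 4 (not isolated)
Conditions: N,N-diethylaniline, 190 °C, 3 h
Reagents that add atoms: none
Why: The aromatic propargyl Claisen rearrangement gives 4, which closes the pyran ring by 1,5-hydrogen shift and oxa-6π-electrocyclisation, and because both ortho positions are equivalent only one chromene can form.

**Step 3**
Reactants: 5 6-bromo-2,2-dimethyl-2H-chromene
Product: 6 (3S,4S)-6-bromo-3,4-epoxy-2,2-dimethylchroman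
Conditions: (S,S)-Jacobsen catalyst, [(S,S)-N,N'-bis(3,5-di-tert-butylsalicylidene)cyclohexane-1,2-diaminato]MnCl (3 mol%), 4-phenylpyridine N-oxide (20 mol%), aq NaOCl (pH 11.3, Na2HPO4 buffer), CH2Cl2, 0 °C; recrystallise
Reagents that add atoms: sodium hypochlorite, [Na+].[O-]Cl
Why: In the Jacobsen–Katsuki epoxidation, 6-substituted 2,2-dimethylchromenes are the best substrate class (typically ≥95% ee, upgraded by recrystallisation), and the (S,S)-catalyst delivers oxygen to the face that gives the (3S,4S)-epoxide, which sets the chromanol carbon.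

**Step 4**
Reactants: 6 (3S,4S)-6-bromo-3,4-epoxy-2,2-dimethylchroman
Product: 7 (3S)-6-bromo-2,2-dimethylchroman-3-ol
Conditions: LiAlH4 (0.6 equiv), THF, 0 °C, 45 min; H2O/aq NaOH work-up
Reagents that add atoms: none
Why: SN2 hydride opening occurs at the benzylic C4 because C3 is neopentyl-like next to the gem-dimethyl carbon, so the C3–O bond keeps its (S) configuration and the short time at 0 °C spares the aryl bromide.

**Step 5**
Reactants: 7 (3S)-6-bromo-2,2-dimethylchroman-3-ol
Product: 8 (3S)-3-(benzyloxy)-6-bromo-2,2-dimethylchroman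
Conditions: NaH, BnBr, n-Bu4NI (cat.), DMF, 0 °C to rt
Reagents that add atoms: benzyl bromide, BrCc1ccccc1
Why: Williamson etherification of the sodium alkoxide does not touch the carbinol C–O bond and installs a group that survives Grignard, strong-base, acid and oxidation chemistry.

**Step 6**
Reactants: 8 (3S)-3-(benzyloxy)-6-bromo-2,2-dimethylchroman; 9 methyl (2R)-oxirane-2-carboxylate
Product: 11 methyl (2R)-3-[(3S)-3-(benzyloxy)-2,2-dimethylchroman-6-yl]-2-hydroxypropanoate, via arylmagnesium bromide 10 (not isolated)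
Conditions: Mg turnings, I2 (cat.), THF, 50 °C; then CuBr·SMe2 (10 mol%), 9, −40 to −20 °C; aq NH4Cl
Reagents that add atoms: none
Why: Copper-catalysed Grignard opening of the epoxide (organocuprate SN2) at the unsubstituted CH2 of the glycidate outruns ester attack at −40 °C, and since the C2–O bond is never broken the (R) centre of 9 is carried unchanged into 11.

**Step 7**
Reactants: 11 methyl (2R)-3-[(3S)-3-(benzyloxy)-2,2-dimethylchroman-6-yl]-2-hydroxypropanoate
Product: 12 (2R)-3-[(3S)-3-(benzyloxy)-2,2-dimethylchroman-6-yl]-2-hydroxypropanoic acid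
Conditions: LiOH·H2O, THF–H2O, 0 °C; then 1 M HCl
Reagents that add atoms: lithium hydroxide, [Li+].[OH-]
Why: Mild saponification at 0 °C cleaves the unhindered methyl ester without measurable epimerisation of the α-hydroxy centre.

**Step 8**
Reactants: 12 (2R)-3-[(3S)-3-(benzyloxy)-2,2-dimethylchroman-6-yl]-2-hydroxypropanoic acid; 13 pivalaldehyde
Product: 14 (2R,5R)-5-{[(3S)-3-(benzyloxy)-2,2-dimethylchroman-6-yl]methyl}-2-tert-butyl-1,3-dioxolan-4-one (cis)
Conditions: 13 (4 equiv), TsOH·H2O (5 mol%), hexane–toluene 3:1, reflux, Dean–Stark; chromatography, then crystallisation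
Reagents that add atoms: none
Why: In this Seebach acetalisation (self-regeneration of stereocentres) the thermodynamically preferred cis-dioxolanone dominates (about 5–10:1), so the (5R) centre dictates the new (2R) acetal centre, and the minor trans isomer is separated.

**Step 9**
Reactants: 14 (2R,5R)-5-{[(3S)-3-(benzyloxy)-2,2-dimethylchroman-6-yl]methyl}-2-tert-butyl-1,3-dioxolan-4-one; 15 3,4-bis(benzyloxy)benzaldehyde
Product: 17 (2R,5S)-5-{[3,4-bis(benzyloxy)phenyl](hydroxy)methyl}-5-{[(3S)-3-(benzyloxy)-2,2-dimethylchroman-6-yl]methyl}-2-tert-butyl-1,3-dioxolan-4-one (carbinol epimers), via lithium enolate 16 (not isolated)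
Conditions: LiN(iPr)2 (commercial solution, 1.1 equiv), THF, −78 °C, 40 min; 15, −78 °C, 2 h; AcOH quench at −78 °C
Reagents that add atoms: none
Why: In this intermolecular aldol addition the planar enolate 16 keeps only the acetal centre, whose tert-butyl group blocks one face, so the aldehyde bonds anti to it (typically >95:5) and takes the place of the former hydrogen to give the (5S) quaternary carbon, while the carbinol mixture is erased in step 10.

**Step 10**
Reactants: 17 aldol adduct
Product: 18 (2R,5S)-5-[3,4-bis(benzyloxy)benzoyl]-5-{[(3S)-3-(benzyloxy)-2,2-dimethylchroman-6-yl]methyl}-2-tert-butyl-1,3-dioxolan-4-one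
Conditions: Dess–Martin periodinane (1.5 equiv), CH2Cl2, rt
Reagents that add atoms: none
Why: Dess–Martin oxidation converts both carbinol epimers into one aryl ketone under non-basic conditions, so retro-aldol is avoided, and the adjacent quaternary carbon has no hydrogen to epimerise.

**Step 11**
Reactants: 18 aroyl dioxolanone
Product: 19 methyl (2S)-2-{[(3S)-3-(benzyloxy)-2,2-dimethylchroman-6-yl]methyl}-3-[3,4-bis(benzyloxy)phenyl]-2-hydroxy-3-oxopropanoate
Conditions: HCl in MeOH (1.25 M, commercial), 50 °C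
Reagents that add atoms: methanol, CO
Why: Acid-catalysed methanolysis of the activated acylal-type lactone releases the methyl ester and the tertiary alcohol, and acid is chosen over methoxide because alkoxide would cleave the non-enolisable β-keto ester by retro-Claisen reaction.

**Step 12**
Reactants: 19 α-hydroxy-β-keto ester; 20 methoxyacetyl chloride
Product: 21 methyl (2S)-2-{[(3S)-3-(benzyloxy)-2,2-dimethylchroman-6-yl]methyl}-3-[3,4-bis(benzyloxy)phenyl]-2-[(methoxyacetyl)oxy]-3-oxopropanoate
Conditions: 20 (3 equiv), pyridine (5 equiv), DMAP (0.3 equiv), CH2Cl2, 0 to 35 °C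
Reagents that add atoms: none
Why: DMAP-catalysed O-acylation with a small, activated acid chloride is the most dependable way to esterify a hindered tertiary alcohol, and it brings in C4, C5 and the enol methyl ether of the future furanone in one piece.

**Step 13**
Reactants: 21 methoxyacetate
Product: 23 methyl (2S)-3-[3,4-bis(benzyloxy)phenyl]-2-{[(3S)-3-(benzyloxy)-2,2-dimethylchroman-6-yl]methyl}-3-hydroxy-4-methoxy-5-oxotetrahydrofuran-2-carboxylate (mixture at C3/C4), via lithium ester enolate 22 (not isolated)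
Conditions: LiN(SiMe3)2 (1.15 equiv), THF, −78 °C, 1 h; AcOH quench at −78 °C
Reagents that add atoms: none
Why: The methoxyacetate CH2 is the only acidic site, and in this intramolecular aldol addition (5-exo-trig) its lithium enolate adds under kinetic control to the ketone faster than to the ester, while the two new centres form as a mixture that step 14 destroys.

**Step 14**
Reactants: 23 hydroxylactone
Product: 24 methyl (2S)-3-[3,4-bis(benzyloxy)phenyl]-2-{[(3S)-3-(benzyloxy)-2,2-dimethylchroman-6-yl]methyl}-4-methoxy-5-oxo-2,5-dihydrofuran-2-carboxylate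
Conditions: SOCl2 (2.5 equiv), pyridine, CH2Cl2, 0 °C to rt
Reagents that add atoms: none
Why: Dehydration through the chlorosulfite of a tertiary p-alkoxybenzylic alcohol is easy, and the only β-hydrogen is the acidic one α to the lactone carbonyl, so all diastereomers converge on the single possible conjugated alkene.

**Step 15**
Reactants: 24 tribenzyl butenolide
Product: 25 methyl (2S)-3-(3,4-dihydroxyphenyl)-2-{[(3S)-3-hydroxy-2,2-dimethylchroman-6-yl]methyl}-4-methoxy-5-oxo-2,5-dihydrofuran-2-carboxylate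
Conditions: H2 (1 atm), 10% Pd/C, EtOAc–MeOH 1:1, rt, stopped at full conversion
Reagents that add atoms: none
Why: Catalytic hydrogenolysis removes all three benzyl ethers under neutral conditions, while the tetrasubstituted conjugated alkene, the enol methyl ether, the esters and both stereocentres are inert at one atmosphere.

**Compound list**
1 | 4-bromophenol | Oc1ccc(Br)cc1 | starting material
2 | 3-chloro-3-methylbut-1-yne | C#CC(C)(C)Cl | starting material
3 | 1-bromo-4-[(2-methylbut-3-yn-2-yl)oxy]benzene | C#CC(C)(C)Oc1ccc(Br)cc1 | intermediate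
4 | 4-bromo-2-(3-methylbuta-1,2-dien-1-yl)phenol (not isolated) | CC(C)=C=Cc1cc(Br)ccc1O | intermediate
5 | 6-bromo-2,2-dimethyl-2H-chromene | Brc1ccc2c(c1)C=CC(C)(C)O2 | intermediate
6 | (3S,4S)-6-bromo-3,4-epoxy-2,2-dimethylchroman | Brc1ccc2c(c1)[C@@H]3O[C@@H]3C(C)(C)O2 | intermediate
7 | (3S)-6-bromo-2,2-dimethylchroman-3-ol | Brc1ccc2c(c1)C[C@H](O)C(C)(C)O2 | intermediate
8 | (3S)-3-(benzyloxy)-6-bromo-2,2-dimethylchroman | Brc1ccc2c(c1)C[C@H](OCc3ccccc3)C(C)(C)O2 | intermediate
9 | methyl (2R)-oxirane-2-carboxylate (methyl (R)-glycidate) | COC(=O)[C@H]1CO1 | starting material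
10 | [(3S)-3-(benzyloxy)-2,2-dimethylchroman-6-yl]magnesium bromide (not isolated) | Br[Mg]c1ccc2c(c1)C[C@H](OCc3ccccc3)C(C)(C)O2 | intermediate
11 | methyl (2R)-3-[(3S)-3-(benzyloxy)-2,2-dimethylchroman-6-yl]-2-hydroxypropanoate | COC(=O)[C@H](O)Cc1ccc2c(c1)C[C@H](OCc3ccccc3)C(C)(C)O2 | intermediate
12 | (2R)-3-[(3S)-3-(benzyloxy)-2,2-dimethylchroman-6-yl]-2-hydroxypropanoic acid | OC(=O)[C@H](O)Cc1ccc2c(c1)C[C@H](OCc3ccccc3)C(C)(C)O2 | intermediate
13 | pivalaldehyde | CC(C)(C)C=O | starting material
14 | (2R,5R)-5-{[(3S)-3-(benzyloxy)-2,2-dimethylchroman-6-yl]methyl}-2-tert-butyl-1,3-dioxolan-4-one | CC(C)(C)[C@H]1OC(=O)[C@@H](Cc2ccc3c(c2)C[C@H](OCc4ccccc4)C(C)(C)O3)O1 | intermediate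
15 | 3,4-bis(benzyloxy)benzaldehyde | O=Cc1ccc(OCc2ccccc2)c(OCc2ccccc2)c1 | starting material
16 | lithium enolate of 14 (not isolated) | CC(C)(C)[C@H]1OC([O-])=C(Cc2ccc3c(c2)C[C@H](OCc4ccccc4)C(C)(C)O3)O1.[Li+] | intermediate
17 | (2R,5S)-aldol adduct, carbinol epimers | CC(C)(C)[C@H]1OC(=O)[C@](Cc2ccc3c(c2)C[C@H](OCc4ccccc4)C(C)(C)O3)(C(O)c2ccc(OCc3ccccc3)c(OCc3ccccc3)c2)O1 | intermediate
18 | (2R,5S)-5-[3,4-bis(benzyloxy)benzoyl] dioxolanone | CC(C)(C)[C@H]1OC(=O)[C@](Cc2ccc3c(c2)C[C@H](OCc4ccccc4)C(C)(C)O3)(C(=O)c2ccc(OCc3ccccc3)c(OCc3ccccc3)c2)O1 | intermediate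
19 | methyl (2S)-2-{[(3S)-3-(benzyloxy)-2,2-dimethylchroman-6-yl]methyl}-3-[3,4-bis(benzyloxy)phenyl]-2-hydroxy-3-oxopropanoate | COC(=O)[C@](O)(Cc1ccc2c(c1)C[C@H](OCc3ccccc3)C(C)(C)O2)C(=O)c1ccc(OCc2ccccc2)c(OCc2ccccc2)c1 | intermediate
20 | methoxyacetyl chloride | COCC(=O)Cl | starting material
21 | methoxyacetate ester of 19 | COC(=O)[C@](OC(=O)COC)(Cc1ccc2c(c1)C[C@H](OCc3ccccc3)C(C)(C)O2)C(=O)c1ccc(OCc2ccccc2)c(OCc2ccccc2)c1 | intermediate
22 | lithium ester enolate of 21 (not isolated) | COC(=O)[C@](OC([O-])=COC)(Cc1ccc2c(c1)C[C@H](OCc3ccccc3)C(C)(C)O2)C(=O)c1ccc(OCc2ccccc2)c(OCc2ccccc2)c1.[Li+] | intermediate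
23 | (2S)-3-hydroxy-4-methoxy-5-oxotetrahydrofuran-2-carboxylate, mixture at C3/C4 | COC(=O)[C@@]1(Cc2ccc3c(c2)C[C@H](OCc4ccccc4)C(C)(C)O3)OC(=O)C(OC)C1(O)c1ccc(OCc2ccccc2)c(OCc2ccccc2)c1 | intermediate
24 | tribenzyl-protected butenolide | COC(=O)[C@@]1(Cc2ccc3c(c2)C[C@H](OCc4ccccc4)C(C)(C)O3)OC(=O)C(OC)=C1c1ccc(OCc2ccccc2)c(OCc2ccccc2)c1 | intermediate
25 | CNP0289675.4 | COC(=O)[C@@]1(Cc2ccc3c(c2)C[C@H](O)C(C)(C)O3)OC(=O)C(OC)=C1c1ccc(O)c(O)c1 | target

**Step count and weak points**
Total steps: 15. Longest linear sequence: 15 (1 to 25), since 2, 9, 13, 15 and 20 are purchased.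

The three steps most likely to fail are 13, 12 and 9.

Step 13 carries the highest risk. Enolate 22 can also attack the neighbouring methyl ester (Dieckmann closure to a 3-methoxytetronate). The hindered, electron-rich aryl ketone may also favour retro-aldol. The fallback replaces aldol plus dehydration by an intramolecular Horner–Wadsworth–Emmons olefination, whose stabilised phosphonate anion does not acylate on esters.
- Commercial methyl 2-(dimethoxyphosphoryl)-2-methoxyacetate is saponified with one equivalent of LiOH to 2-(dimethoxyphosphoryl)-2-methoxyacetic acid F1.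
- Setting out from 19, DCC/DMAP coupling with F1 gives the phosphonoacetate ester F2.
- LiCl/DBU in MeCN at rt then closes the ring with loss of phosphate.
- The route is rejoined at 24, bypassing 21 to 23.

Step 12 may fail because the tertiary alcohol of 19, flanked by ester, aroyl and benzyl groups, may acylate poorly. The fallback forms the C–C bond first and lets the C–O bond form intramolecularly.
- Setting out from 19, three equivalents of the lithium enolate of methyl methoxyacetate (LiN(iPr)2, THF, −78 °C) are added. The first deprotonates the hydroxyl group, and the chelated ketone then takes up the second in an intermolecular aldol addition.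
- This gives the dihydroxy diester F3.
- On warming, or with catalytic TsOH, the tertiary hydroxyl of F3 closes onto the new ester as a five-membered lactone.
- The route is rejoined at 23.

Step 9 may fail because the aldolate from a tetrasubstituted enolate and an electron-rich aldehyde is reversible, and enolate 16 is thermally fragile. The fallback is an irreversible crossed Claisen-type C-acylation.
- Setting out from 15, Pinnick oxidation (NaClO2, NaH2PO4, 2-methylbut-2-ene) gives 3,4-bis(benzyloxy)benzoic acid F4.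
- (COCl)2 with catalytic DMF gives 3,4-bis(benzyloxy)benzoyl chloride F5.
- Enolate 16, made from 14 as before, is acylated with F5 at −78 °C on the face anti to the tert-butyl group.
- The product has no acidic hydrogen, so one equivalent of enolate suffices.
- The route is rejoined at 18, skipping 17 and step 10.

**Further compounds**
F1 | step 13 | 2-(dimethoxyphosphoryl)-2-methoxyacetic acid | COC(C(=O)O)P(=O)(OC)OC
F2 | step 13 | methyl (2S)-2-{[(3S)-3-(benzyloxy)-2,2-dimethylchroman-6-yl]methyl}-3-[3,4-bis(benzyloxy)phenyl]-2-{[2-(dimethoxyphosphoryl)-2-methoxyacetyl]oxy}-3-oxopropanoate | COC(=O)[C@](OC(=O)C(OC)P(=O)(OC)OC)(Cc1ccc2c(c1)C[C@H](OCc3ccccc3)C(C)(C)O2)C(=O)c1ccc(OCc2ccccc2)c(OCc2ccccc2)c1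
F3 | step 12 | dimethyl (2S)-2-{[(3S)-3-(benzyloxy)-2,2-dimethylchroman-6-yl]methyl}-3-[3,4-bis(benzyloxy)phenyl]-2,3-dihydroxy-4-methoxypentanedioate (mixture at C3/C4) | COC(=O)[C@](O)(Cc1ccc2c(c1)C[C@H](OCc3ccccc3)C(C)(C)O2)C(O)(C(OC)C(=O)OC)c1ccc(OCc2ccccc2)c(OCc2ccccc2)c1
F4 | step 9 | 3,4-bis(benzyloxy)benzoic acid | OC(=O)c1ccc(OCc2ccccc2)c(OCc2ccccc2)c1
F5 | step 9 | 3,4-bis(benzyloxy)benzoyl chloride | ClC(=O)c1ccc(OCc2ccccc2)c(OCc2ccccc2)c1
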